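Ring C is disconnected at O1–C8a and C3–C4, which splits the target into a ring A 2-bromoaroyl unit (C4, C4a, C8a) and a ring B enamine that carries C2 and C3. The key step exploits the ortho relation of C8a to the C4 carbonyl on ring A: in one flask the acid chloride C-acylates the enamine β-carbon C3, water unmasks the enol oxygen O1 at C2, and the C4 carbonyl then steers copper-catalysed O-arylation onto C8a, giving the isoflavone. Reduction and dehydration give the isoflav-3-ene, and asymmetric hydroboration of C3=C4 sets both stereocentres trans before hydrogenolysis of the benzyl ethers.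

Key step: step 5

Assumption: diethyl (pyrrolidin-1-ylmethyl)phosphonate and 2-bromo-3,4,5-trimethoxybenzoic acid are taken as catalogue chemicals.

Step 1
Reactants: 1 2-hydroxy-3,4-dimethoxybenzaldehyde
Product: 3 2,5-dihydroxy-3,4-dimethoxybenzaldehyde, via aryl sulfate 2 (not isolated)
Conditions: K2S2O8, aq. KOH, 10–20 °C; then aq. HCl, 80 °C; under N2
Reagents that add atoms: potassium peroxodisulfate [K+].[K+].[O-]S(=O)(=O)OOS(=O)(=O)[O-]
Why: Elbs persulfate oxidation: the phenoxide attacks a peroxide oxygen through its free para carbon (both ortho positions are blocked), and acid hydrolysis of the aryl sulfate unveils the hydroquinone pattern of ring B.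

Step 2
Reactants: 3 2,5-dihydroxy-3,4-dimethoxybenzaldehyde
Product: 4 2,5-bis(benzyloxy)-3,4-dimethoxybenzaldehyde
Conditions: BnBr, K2CO3, DMF, 60 °C, under argon
Reagents that add atoms: benzyl bromide BrCc1ccccc1
Why: Williamson etherification masks both phenols as benzyl ethers, which should survive organolithium base, copper catalysis, hydride and borane and can be removed at the end without acid.

Step 3
Reactants: 4 2,5-bis(benzyloxy)-3,4-dimethoxybenzaldehyde; 5 diethyl (pyrrolidin-1-ylmethyl)phosphonate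
Product: 6 (E)-1-{2-[2,5-bis(benzyloxy)-3,4-dimethoxyphenyl]ethenyl}pyrrolidine
Conditions: n-BuLi, THF, −78 °C; then 4, −78 °C to reflux; non-aqueous work-up
Reagents that add atoms: none
Why: Horner–Wadsworth–Emmons olefination with the α-amino phosphonate anion homologates the aldehyde to the conjugated (E)-enamine, whose β-carbon is the future C3 and whose nitrogen-bearing carbon is the future C2.

Step 4
Reactants: 7 2-bromo-3,4,5-trimethoxybenzoic acid
Product: 8 2-bromo-3,4,5-trimethoxybenzoyl chloride
Conditions: (COCl)2, DMF (cat.), CH2Cl2, 0 °C to rt; evaporate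
Reagents that add atoms: oxalyl chloride ClC(=O)C(=O)Cl
Why: Standard acid chloride formation through the chloroiminium catalyst activates the future C4 of ring A for C-acylation.

Step 5
Reactants: 6 (E)-1-{2-[2,5-bis(benzyloxy)-3,4-dimethoxyphenyl]ethenyl}pyrrolidine; 8 2-bromo-3,4,5-trimethoxybenzoyl chloride
Product: 11 3-[2,5-bis(benzyloxy)-3,4-dimethoxyphenyl]-6,7,8-trimethoxy-4H-chromen-4-one, via enaminone 9 (not isolated), via hydroxymethylene ketone 10 (not isolated)
Conditions: Et3N, 1,4-dioxane, 10 °C to rt; then 1 M aq. HCl, rt; then K2CO3, CuI (10 mol %), 1,10-phenanthroline (20 mol %), 100 °C; one flask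
Reagents that add atoms: water O
Why: The enamine β-carbon C3 attacks the acid chloride (Stork C-acylation, forming C3–C4) and Et3N removes the C3 proton to give vinylogous amide 9; aqueous acid hydrolyses 9 to enol 10, placing O1 on C2; carbonate then forms the β-oxo-enolate, which chelates monovalent copper next to the ortho C8a–Br bond, so that oxidative addition and C–O reductive elimination forge O1–C8a (Ullmann-type O-arylation). The closest known reaction types are the Grohe–Heitzer cycloaracylation of 2-halobenzoyl chlorides with enamines and the copper-catalysed closure of 2-haloaryl 1,3-dicarbonyl compounds to chromones. Ring C closes in a 6-exo-trig mode, the enolate oxygen attacking arene carbon C8a with the C–Br bond exocyclic to the new ring. No stereocentre is formed. The step needs C-acylation, and intramolecular O-arylation in preference to N-arylation by liberated pyrrolidine or retro-Claisen loss of the formyl carbon; the tertiary enamine can react only at carbon, and enolate chelation together with the mild carbonate base should favour the six-membered closure.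

Step 6
Reactants: 11 3-[2,5-bis(benzyloxy)-3,4-dimethoxyphenyl]-6,7,8-trimethoxy-4H-chromen-4-one
Product: 13 3-[2,5-bis(benzyloxy)-3,4-dimethoxyphenyl]-6,7,8-trimethoxy-2H-chromene, via isoflavan-4-ol 12 (not isolated)
Conditions: NaBH4, THF/EtOH, 0 °C to rt; aqueous work-up; then TsOH·H2O (5 mol %), toluene, 80 °C
Reagents that add atoms: none
Why: Borohydride reduces the vinylogous ester by 1,4- and then 1,2-hydride addition, and acid-catalysed E1 dehydration through the C4 benzylic cation (stabilised by O1 and the C7 methoxy group) gives the conjugated C3=C4 alkene, the 2'-oxygen being benzylated so that it cannot trap the cation.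

Step 7
Reactants: 13 3-[2,5-bis(benzyloxy)-3,4-dimethoxyphenyl]-6,7,8-trimethoxy-2H-chromene
Product: 15 (3S,4R)-3-[2,5-bis(benzyloxy)-3,4-dimethoxyphenyl]-6,7,8-trimethoxychroman-4-ol, via alkylborane 14 (not isolated)
Conditions: IpcBH2 (prepared from (+)-α-pinene), THF, −25 °C; then NaOH, H2O2, 0 °C to rt
Reagents that add atoms: hydrogen peroxide OO
Why: Asymmetric hydroboration: the bulky chiral monoalkylborane adds H–B syn across C3=C4 with boron on the less substituted C4 and hydrogen on C3, so that oxidation with retention gives the 3,4-trans alcohol, and the reagent from (+)-α-pinene is expected, by analogy with 1-phenylcyclohexene (which leads to the spatially equivalent (1S,2R)-trans-2-phenylcyclohexanol), to attack the face that sets C3 as S and C4 as R.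

Step 8
Reactants: 15 (3S,4R)-3-[2,5-bis(benzyloxy)-3,4-dimethoxyphenyl]-6,7,8-trimethoxychroman-4-ol
Product: 16 (3S,4R)-3-(2,5-dihydroxy-3,4-dimethoxyphenyl)-6,7,8-trimethoxychroman-4-ol
Conditions: H2 (1 atm), 10% Pd/C (acid-free), EtOAc, rt; work-up under argon
Reagents that add atoms: none
Why: Hydrogenolysis of the two aryl benzyl ethers under neutral conditions should free the hydroquinone without ionising the C4 carbinol, which under acid would be trapped by the 2'-hydroxyl as a pterocarpan; no stereocentre is touched.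

Compound list
1 | 2-hydroxy-3,4-dimethoxybenzaldehyde | O=Cc1ccc(OC)c(OC)c1O | starting material
2 | potassium 3-formyl-4-hydroxy-5,6-dimethoxyphenyl sulfate | [K+].O=Cc1cc(OS(=O)(=O)[O-])c(OC)c(OC)c1O | intermediate
3 | 2,5-dihydroxy-3,4-dimethoxybenzaldehyde | O=Cc1cc(O)c(OC)c(OC)c1O | intermediate
4 | 2,5-bis(benzyloxy)-3,4-dimethoxybenzaldehyde | O=Cc1cc(OCc2ccccc2)c(OC)c(OC)c1OCc1ccccc1 | intermediate
5 | diethyl (pyrrolidin-1-ylmethyl)phosphonate | CCOP(=O)(CN1CCCC1)OCC | starting material
6 | (E)-1-{2-[2,5-bis(benzyloxy)-3,4-dimethoxyphenyl]ethenyl}pyrrolidine | C1CCN(C1)/C=C/c1cc(OCc2ccccc2)c(OC)c(OC)c1OCc1ccccc1 | intermediate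
7 | 2-bromo-3,4,5-trimethoxybenzoic acid | COc1cc(C(=O)O)c(Br)c(OC)c1OC | starting material
8 | 2-bromo-3,4,5-trimethoxybenzoyl chloride | COc1cc(C(=O)Cl)c(Br)c(OC)c1OC | intermediate
9 | 2-[2,5-bis(benzyloxy)-3,4-dimethoxyphenyl]-1-(2-bromo-3,4,5-trimethoxyphenyl)-3-(pyrrolidin-1-yl)prop-2-en-1-one | COc1cc(C(=O)C(=CN2CCCC2)c2cc(OCc3ccccc3)c(OC)c(OC)c2OCc2ccccc2)c(Br)c(OC)c1OC | intermediate
10 | 2-[2,5-bis(benzyloxy)-3,4-dimethoxyphenyl]-1-(2-bromo-3,4,5-trimethoxyphenyl)-3-hydroxyprop-2-en-1-one | COc1cc(C(=O)C(=CO)c2cc(OCc3ccccc3)c(OC)c(OC)c2OCc2ccccc2)c(Br)c(OC)c1OC | intermediate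
11 | 3-[2,5-bis(benzyloxy)-3,4-dimethoxyphenyl]-6,7,8-trimethoxy-4H-chromen-4-one | COc1cc2c(=O)c(-c3cc(OCc4ccccc4)c(OC)c(OC)c3OCc3ccccc3)coc2c(OC)c1OC | intermediate
12 | 3-[2,5-bis(benzyloxy)-3,4-dimethoxyphenyl]-6,7,8-trimethoxychroman-4-ol (mixture of stereoisomers) | COc1cc2C(O)C(c3cc(OCc4ccccc4)c(OC)c(OC)c3OCc3ccccc3)COc2c(OC)c1OC | intermediate
13 | 3-[2,5-bis(benzyloxy)-3,4-dimethoxyphenyl]-6,7,8-trimethoxy-2H-chromene | COc1cc2C=C(c3cc(OCc4ccccc4)c(OC)c(OC)c3OCc3ccccc3)COc2c(OC)c1OC | intermediate
14 | {(3S,4R)-3-[2,5-bis(benzyloxy)-3,4-dimethoxyphenyl]-6,7,8-trimethoxychroman-4-yl}(isopinocampheyl)borane | COc1cc2c(c(OC)c1OC)OC[C@H](c1cc(OCc3ccccc3)c(OC)c(OC)c1OCc1ccccc1)[C@H]2B[C@@H]1C[C@@H]2C[C@@H](C2(C)C)[C@H]1C | intermediate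
15 | (3S,4R)-3-[2,5-bis(benzyloxy)-3,4-dimethoxyphenyl]-6,7,8-trimethoxychroman-4-ol | COc1cc2c(c(OC)c1OC)OC[C@H](c1cc(OCc3ccccc3)c(OC)c(OC)c1OCc1ccccc1)[C@H]2O | intermediate
16 | (3S,4R)-3-(2,5-dihydroxy-3,4-dimethoxyphenyl)-6,7,8-trimethoxychroman-4-ol | COc1cc2c(c(OC)c1OC)OC[C@H](c1cc(O)c(OC)c(OC)c1O)[C@H]2O | target

Total step count: 8
Longest linear sequence: 7 steps (steps 1, 2, 3, 5, 6, 7, 8); step 4 is the ring A branch.

Steps most likely to fail

Step 5. Oxidative addition at the C8a–Br bond, which is flanked by the C8 methoxy group and the acyl group, may be slow, so that hydrolytic loss of the formyl carbon or N-arylation by pyrrolidine competes with ring closure. The fallback sets out from enaminone 9, isolated after the acylation stage. Palladium-catalysed hydroxylation of its C–Br bond (Pd2(dba)3, tBuXPhos, KOH, 1,4-dioxane/H2O, 100 °C) should give the 2-hydroxyaryl enaminone F1. Its phenol oxygen then closes ring C by conjugate addition at C2 and loss of pyrrolidine, which comes back to isoflavone 11. In this variant O1 is put on ring A first and the ring is closed at O1–C2.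

Step 7. Facial discrimination by the borane on this hindered diaryl alkene may be poor, or some boron may be delivered to C3, which would erode enantiomeric purity and regiochemistry. The fallback sets out from isoflavone 11. Asymmetric transfer hydrogenation with dynamic kinetic resolution (RuCl[(S,S)-TsDPEN](p-cymene), HCO2H/Et3N, EtOAc, 40 °C) should give the cis-(3S,4S) alcohol F2. Mitsunobu inversion at C4 (4-nitrobenzoic acid, PPh3, DIAD, toluene, 0 °C) leads to the trans 4-nitrobenzoate F3, and methanolysis (K2CO3, MeOH) comes back to 15, bypassing 13.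

Step 1. Over-oxidation of the electron-rich phenolate and incomplete conversion are typical of the persulfate oxidation. The fallback sets out from 1. Bromination para to the phenol (NBS, MeCN, 0 °C) should give 5-bromo-2-hydroxy-3,4-dimethoxybenzaldehyde F4, and benzylation (BnBr, K2CO3, DMF) gives 2-(benzyloxy)-5-bromo-3,4-dimethoxybenzaldehyde F5. Palladium-catalysed C–O coupling with benzyl alcohol (Pd(OAc)2, RockPhos, Cs2CO3, toluene, 90 °C) then installs the second benzyloxy group and comes back to 4, bypassing 3.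

Further compounds
F1 | step 5 | 2-[2,5-bis(benzyloxy)-3,4-dimethoxyphenyl]-1-(2-hydroxy-3,4,5-trimethoxyphenyl)-3-(pyrrolidin-1-yl)prop-2-en-1-one | COc1cc(C(=O)C(=CN2CCCC2)c2cc(OCc3ccccc3)c(OC)c(OC)c2OCc2ccccc2)c(O)c(OC)c1OC
F2 | step 7 | (3S,4S)-3-[2,5-bis(benzyloxy)-3,4-dimethoxyphenyl]-6,7,8-trimethoxychroman-4-ol | COc1cc2c(c(OC)c1OC)OC[C@H](c1cc(OCc3ccccc3)c(OC)c(OC)c1OCc1ccccc1)[C@@H]2O
F3 | step 7 | (3S,4R)-3-[2,5-bis(benzyloxy)-3,4-dimethoxyphenyl]-6,7,8-trimethoxychroman-4-yl 4-nitrobenzoate | COc1cc2c(c(OC)c1OC)OC[C@H](c1cc(OCc3ccccc3)c(OC)c(OC)c1OCc1ccccc1)[C@H]2OC(=O)c1ccc(cc1)[N+](=O)[O-]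
F4 | step 1 | 5-bromo-2-hydroxy-3,4-dimethoxybenzaldehyde | O=Cc1cc(Br)c(OC)c(OC)c1O
F5 | step 1 | 2-(benzyloxy)-5-bromo-3,4-dimethoxybenzaldehyde | O=Cc1cc(Br)c(OC)c(OC)c1OCc1ccccc1
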